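Ring A of calyxin B (C1' acyl, C2' OH, C3' bearing C7, C4' OH, C5' H, C6' OMe) is a mono-O-methylated acylphloroglucinol. Its oxygen-bearing carbons C2', C4' and C6' are therefore read as the carbonyl carbons of a linear keto ester, and the ring is disconnected at C1'–C2'. One base-mediated Claisen cyclisation makes that bond, closes and aromatises ring A, and leaves the cinnamoyl ketone, the 6'-methyl ether and the C7 branch in their final positions. The precursor is an open-chain methyl 5-methoxy-3,7-dioxonona-4,8-dienoate carrying the silylated diarylheptenyl unit on C2, with the C6' carbonyl masked as an E methyl enol ether.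

Key step: step 11

Remarks
- TBS = tert-butyldimethylsilyl; TBSO = tert-butyldimethylsilyloxy.
- The heptenyl chain is numbered C1 (benzylic CH2 next to ring D) to C7 (diarylmethine); ring A is numbered C1' (acyl) to C6' (OMe); ring B is the cinnamoyl aryl group and ring C the aryl group on C7.
- The four starting materials, including the silylated benzaldehyde and the methyl ester of 3-(4-hydroxyphenyl)propanoic acid, are assumed to be purchased.
- All four hydroxyl groups to be masked are carried as TBS ethers, and the cyclisation uses a non-nucleophilic amide base, so that the aryl silyl ethers survive and a single buffered fluoride step finishes the synthesis.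

Step 1
Reactants: 1 methyl 3-(4-hydroxyphenyl)propanoate
Product: 2 methyl 3-[4-(TBSO)phenyl]propanoate
Conditions: TBSCl, imidazole, DMF, rt
Reagents that add atoms: tert-butyldimethylsilyl chloride, CC(C)(C)[Si](C)(C)Cl
Why: Silylation of a phenol with a silyl chloride and imidazole is routine and masks the ring D hydroxyl for the basic steps ahead.

Step 2
Reactants: 2 methyl 3-[4-(TBSO)phenyl]propanoate
Product: 3 3-[4-(TBSO)phenyl]propanal
Conditions: i-Bu2AlH (1.05 equiv), CH2Cl2, −78 °C; aq potassium sodium tartrate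
Reagents that add atoms: none
Why: Partial reduction of an ester with i-Bu2AlH at −78 °C should stop at the aldehyde because the aluminium hemiacetal survives until work-up.

Step 3
Reactants: 4 (E)-4-(4-hydroxyphenyl)but-3-en-2-one
Product: 5 (E)-4-[4-(TBSO)phenyl]but-3-en-2-one
Conditions: TBSCl, imidazole, DMF, rt
Reagents that add atoms: tert-butyldimethylsilyl chloride, CC(C)(C)[Si](C)(C)Cl
Why: Phenol silylation as in step 1 masks ring C and leaves the methyl ketone as the only enolisable site.

Step 4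
Reactants: 5 (E)-4-[4-(TBSO)phenyl]but-3-en-2-one; 3 3-[4-(TBSO)phenyl]propanal
Product: 7 (3S,6E)-3-hydroxy-1,7-bis[4-(TBSO)phenyl]hept-6-en-5-one, via boron enolate 6 (not isolated)
Conditions: (−)-B-chlorodiisopinocampheylborane [(−)-Ipc2BCl, from (+)-α-pinene], Et3N, Et2O, 0 °C; then 3, −78 → −20 °C; H2O2, MeOH, pH 7 buffer (NaH2PO4/Na2HPO4), 0 °C
Reagents that add atoms: none
Why: Boron-mediated aldol addition of a methyl ketone: the diisopinocampheylborinate enolate 6 is expected to attack the Re face of aldehyde 3 and so set C3 as S with moderate to good enantioselectivity, the minor enantiomer being removed after step 6.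

Step 5
Reactants: 7 (3S,6E)-3-hydroxy-1,7-bis[4-(TBSO)phenyl]hept-6-en-5-one
Product: 8 (3S,6E)-3-(TBSO)-1,7-bis[4-(TBSO)phenyl]hept-6-en-5-one
Conditions: TBSOTf, 2,6-lutidine, CH2Cl2, −78 °C
Reagents that add atoms: tert-butyldimethylsilyl trifluoromethanesulfonate, CC(C)(C)[Si](C)(C)OS(=O)(=O)C(F)(F)F
Why: Silylation of the secondary alcohol with a silyl triflate and a hindered pyridine base at low temperature should avoid β-elimination of the aldol and leaves C3 untouched.

Step 6
Reactants: 8 (3S,6E)-3-(TBSO)-1,7-bis[4-(TBSO)phenyl]hept-6-en-5-one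
Product: 9 (3S,5S,6E)-3-(TBSO)-1,7-bis[4-(TBSO)phenyl]hept-6-en-5-ol
Conditions: (R)-1-methyl-3,3-diphenyltetrahydro-1H,3H-pyrrolo[1,2-c][1,3,2]oxazaborole (0.2 equiv), BH3·SMe2, THF, −30 °C; MeOH
Reagents that add atoms: none
Why: Corey–Bakshi–Shibata reduction of an enone under catalyst control: with the styryl group as the large substituent the (R)-oxazaborolidine should give the 5S carbinol (3,5-syn), and material of the wrong C3 configuration from step 4 becomes the 3,5-anti diastereomer, which chromatography should remove here.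

Step 7
Reactants: 9 (3S,5S,6E)-3-(TBSO)-1,7-bis[4-(TBSO)phenyl]hept-6-en-5-ol
Product: 11 methyl (3S,4E,7S)-7-(TBSO)-3,9-bis[4-(TBSO)phenyl]non-4-enoate, via ketene acetal 10 (not isolated)
Conditions: MeC(OMe)3 (excess), EtCO2H (cat.), xylene, 135 °C, MeOH distilled off
Reagents that add atoms: trimethyl orthoacetate, CC(OC)(OC)OC
Why: Johnson–Claisen rearrangement: the mixed ketene acetal 10 rearranges through a chair transition state with C4 equatorial, which passes the C5 configuration suprafacially to C7 (5S gives the C7 configuration of the target, labelled 3S in this ester) and forms the E C5=C6 alkene.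

Step 8
Reactants: 12 4-methoxy-6-methyl-2H-pyran-2-one; 13 4-(TBSO)benzaldehyde
Product: 15 6-{2-hydroxy-2-[4-(TBSO)phenyl]ethyl}-4-methoxy-2H-pyran-2-one (racemic), via lithiated pyranone 14 (not isolated)
Conditions: LiN(SiMe3)2 (1.1 equiv), THF, −78 °C; then 13, −78 °C; AcOH
Reagents that add atoms: none
Why: Vinylogous aldol addition: the amide base removes a proton from the C6 methyl group and the resulting extended enolate 14 adds to the aldehyde; the new carbinol centre is racemic and disappears in step 9.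

Step 9
Reactants: 15 6-{2-hydroxy-2-[4-(TBSO)phenyl]ethyl}-4-methoxy-2H-pyran-2-one
Product: 17 4-methoxy-6-{(E)-2-[4-(TBSO)phenyl]ethenyl}-2H-pyran-2-one, via mesylate 16 (not isolated)
Conditions: MsCl, Et3N, CH2Cl2, 0 °C; then DBU, rt
Reagents that add atoms: none
Why: Mesylation followed by E1cB elimination across the vinylogously acidic CH2 group should give the fully conjugated styrylpyranone with the thermodynamically preferred E geometry.

Step 10
Reactants: 11 methyl (3S,4E,7S)-7-(TBSO)-3,9-bis[4-(TBSO)phenyl]non-4-enoate; 17 4-methoxy-6-{(E)-2-[4-(TBSO)phenyl]ethenyl}-2H-pyran-2-one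
Product: 19 methyl (4E,8E)-2-{(1R,2E,5S)-5-(TBSO)-1,7-bis[4-(TBSO)phenyl]hept-2-en-1-yl}-5-methoxy-3,7-dioxo-9-[4-(TBSO)phenyl]nona-4,8-dienoate (C2 epimers, partly enolised), via lithium enolate 18 (not isolated)
Conditions: LiN(SiMe3)2 (2.3 equiv), THF, −78 °C; then 17, −78 → −40 °C; AcOH, −78 °C; pH 7 buffer (NaH2PO4/Na2HPO4)
Reagents that add atoms: none
Why: Claisen-type C-acylation of an ester enolate by an enol lactone: 18 adds to the lactone carbonyl (the future C4'), the ring opens to the enolate of the cinnamoyl ketone, and the second equivalent of base removes the now acidic C3' proton; the cis ring relationship across the pyranone C3=C4 bond becomes the E enol ether, C7 is not touched, and cold protonation should return 19 before it cyclises.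

Step 11
Reactants: 19 methyl (4E,8E)-2-{(1R,2E,5S)-5-(TBSO)-1,7-bis[4-(TBSO)phenyl]hept-2-en-1-yl}-5-methoxy-3,7-dioxo-9-[4-(TBSO)phenyl]nona-4,8-dienoate
Product: 21 (E)-1-{2,4-dihydroxy-6-methoxy-3-[(1S,2E,5S)-5-(TBSO)-1,7-bis[4-(TBSO)phenyl]hept-2-en-1-yl]phenyl}-3-[4-(TBSO)phenyl]prop-2-en-1-one (tetra-TBS ether of calyxin B), via dilithium dienolate 20 (not isolated)
Conditions: LiN(SiMe3)2 (3.3 equiv), THF, −78 → 0 °C; AcOH, pH 7 buffer (NaH2PO4/Na2HPO4)
Reagents that add atoms: none
Why: The base removes the C3' proton and then a C1' proton to give dienolate 20, whose C1' terminus adds to the C2' ester carbonyl on warming; methoxide leaves and the cyclohexadienone tautomerises to the bis-phenoxide of 21, which makes the closure irreversible. The closest known reaction is the base-mediated intramolecular Claisen (Dieckmann-type) condensation of 3,5,7-tricarbonyl esters to acylphloroglucinols. Ring A closes in the 6-exo-trig mode, helped by the E geometry of the C5'=C6' enol ether, which keeps C1' and C4' on the same side so that C1' can reach C2'. No stereocentre is created: the C3' centre of 19 becomes aromatic, and the C7 hydrogen (only allylic and benzylic) and C3 are beyond the reach of the base, so both should keep their configuration. The step needs C-acylation at C1' in preference to aldol attack of C3' on the cinnamoyl carbonyl or to O-acylation; an aldol adduct at the fully substituted C3' cannot dehydrate to an arene and should revert, the enol ether fixes the pattern 6'-OMe, 2'-OH, 4'-OH, and only the Claisen product is removed from the equilibria by aromatisation.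

Step 12
Reactants: 21 tetra-TBS ether of calyxin B
Product: 22 calyxin B, (E)-1-{2,4-dihydroxy-3-[(1S,2E,5S)-5-hydroxy-1,7-bis(4-hydroxyphenyl)hept-2-en-1-yl]-6-methoxyphenyl}-3-(4-hydroxyphenyl)prop-2-en-1-one
Conditions: Bu4NF, AcOH (1:1, excess), THF, 0 °C → rt
Reagents that add atoms: none
Why: Fluoride-mediated desilylation removes the three aryl and the one secondary alkyl TBS ether, while acetic acid buffers the phenoxides so that the 2'-hydroxychalcone should not close to a flavanone and the C3 hydroxyl should not add to the allylic diarylmethine; no stereocentre is touched.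

Compound list
1 | methyl 3-(4-hydroxyphenyl)propanoate | COC(=O)CCc1ccc(O)cc1 | starting material
2 | methyl 3-[4-(TBSO)phenyl]propanoate | COC(=O)CCc1ccc(O[Si](C)(C)C(C)(C)C)cc1 | intermediate
3 | 3-[4-(TBSO)phenyl]propanal | O=CCCc1ccc(O[Si](C)(C)C(C)(C)C)cc1 | intermediate
4 | (E)-4-(4-hydroxyphenyl)but-3-en-2-one | CC(=O)/C=C/c1ccc(O)cc1 | starting material
5 | (E)-4-[4-(TBSO)phenyl]but-3-en-2-one | CC(=O)/C=C/c1ccc(O[Si](C)(C)C(C)(C)C)cc1 | intermediate
6 | diisopinocampheylboron enolate of 5 (not isolated) | C=C(OB([C@@H]1C[C@@H]2C[C@H]([C@H]1C)C2(C)C)[C@@H]1C[C@@H]2C[C@H]([C@H]1C)C2(C)C)/C=C/c1ccc(O[Si](C)(C)C(C)(C)C)cc1 | intermediate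
7 | (3S,6E)-3-hydroxy-1,7-bis[4-(TBSO)phenyl]hept-6-en-5-one | O=C(/C=C/c1ccc(O[Si](C)(C)C(C)(C)C)cc1)C[C@@H](O)CCc1ccc(O[Si](C)(C)C(C)(C)C)cc1 | intermediate
8 | (3S,6E)-3-(TBSO)-1,7-bis[4-(TBSO)phenyl]hept-6-en-5-one | O=C(/C=C/c1ccc(O[Si](C)(C)C(C)(C)C)cc1)C[C@@H](O[Si](C)(C)C(C)(C)C)CCc1ccc(O[Si](C)(C)C(C)(C)C)cc1 | intermediate
9 | (3S,5S,6E)-3-(TBSO)-1,7-bis[4-(TBSO)phenyl]hept-6-en-5-ol | O[C@H](/C=C/c1ccc(O[Si](C)(C)C(C)(C)C)cc1)C[C@@H](O[Si](C)(C)C(C)(C)C)CCc1ccc(O[Si](C)(C)C(C)(C)C)cc1 | intermediate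
10 | 1-methoxyethenyl ether (ketene acetal) of 9 at O5 (not isolated) | C=C(OC)O[C@H](/C=C/c1ccc(O[Si](C)(C)C(C)(C)C)cc1)C[C@@H](O[Si](C)(C)C(C)(C)C)CCc1ccc(O[Si](C)(C)C(C)(C)C)cc1 | intermediate
11 | methyl (3S,4E,7S)-7-(TBSO)-3,9-bis[4-(TBSO)phenyl]non-4-enoate | COC(=O)C[C@@H](/C=C/C[C@@H](O[Si](C)(C)C(C)(C)C)CCc1ccc(O[Si](C)(C)C(C)(C)C)cc1)c1ccc(O[Si](C)(C)C(C)(C)C)cc1 | intermediate
12 | 4-methoxy-6-methyl-2H-pyran-2-one | COC1=CC(=O)OC(C)=C1 | starting material
13 | 4-(TBSO)benzaldehyde | O=Cc1ccc(O[Si](C)(C)C(C)(C)C)cc1 | starting material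
14 | 6-(lithiomethyl)-4-methoxy-2H-pyran-2-one (not isolated) | [Li]CC1=CC(OC)=CC(=O)O1 | intermediate
15 | 6-{2-hydroxy-2-[4-(TBSO)phenyl]ethyl}-4-methoxy-2H-pyran-2-one (racemic) | COC1=CC(=O)OC(CC(O)c2ccc(O[Si](C)(C)C(C)(C)C)cc2)=C1 | intermediate
16 | 2-(4-methoxy-2-oxo-2H-pyran-6-yl)-1-[4-(TBSO)phenyl]ethyl methanesulfonate (not isolated) | COC1=CC(=O)OC(CC(OS(C)(=O)=O)c2ccc(O[Si](C)(C)C(C)(C)C)cc2)=C1 | intermediate
17 | 4-methoxy-6-{(E)-2-[4-(TBSO)phenyl]ethenyl}-2H-pyran-2-one | COC1=CC(=O)OC(/C=C/c2ccc(O[Si](C)(C)C(C)(C)C)cc2)=C1 | intermediate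
18 | lithium enolate of ester 11 (not isolated) | COC(O[Li])=C[C@@H](/C=C/C[C@@H](O[Si](C)(C)C(C)(C)C)CCc1ccc(O[Si](C)(C)C(C)(C)C)cc1)c1ccc(O[Si](C)(C)C(C)(C)C)cc1 | intermediate
19 | methyl (4E,8E)-2-{(1R,2E,5S)-5-(TBSO)-1,7-bis[4-(TBSO)phenyl]hept-2-en-1-yl}-5-methoxy-3,7-dioxo-9-[4-(TBSO)phenyl]nona-4,8-dienoate (C2 epimers) | COC(=O)C(C(=O)/C=C(/OC)CC(=O)/C=C/c1ccc(O[Si](C)(C)C(C)(C)C)cc1)[C@@H](/C=C/C[C@@H](O[Si](C)(C)C(C)(C)C)CCc1ccc(O[Si](C)(C)C(C)(C)C)cc1)c1ccc(O[Si](C)(C)C(C)(C)C)cc1 | intermediate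
20 | dilithium dienolate of 19 (C3'/C4' enolate and C1' enolate of the cinnamoyl ketone; not isolated) | COC(=O)C(=C(O[Li])/C=C(/OC)C=C(O[Li])/C=C/c1ccc(O[Si](C)(C)C(C)(C)C)cc1)[C@@H](/C=C/C[C@@H](O[Si](C)(C)C(C)(C)C)CCc1ccc(O[Si](C)(C)C(C)(C)C)cc1)c1ccc(O[Si](C)(C)C(C)(C)C)cc1 | intermediate
21 | tetra-TBS ether of calyxin B | COc1cc(O)c([C@@H](/C=C/C[C@@H](O[Si](C)(C)C(C)(C)C)CCc2ccc(O[Si](C)(C)C(C)(C)C)cc2)c2ccc(O[Si](C)(C)C(C)(C)C)cc2)c(O)c1C(=O)/C=C/c1ccc(O[Si](C)(C)C(C)(C)C)cc1 | intermediate
22 | calyxin B | COc1cc(O)c([C@@H](/C=C/C[C@@H](O)CCc2ccc(O)cc2)c2ccc(O)cc2)c(O)c1C(=O)/C=C/c1ccc(O)cc1 | target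

Total step count: 12. Longest linear sequence: 9 steps (steps 1, 2, 4, 5, 6, 7, 10, 11, 12).

Steps most likely to fail

1. Step 11. Ring closure may be slow because the C2' ester is conjugated to the C3'/C4' enolate, so that loss of aryl silyl groups to the liberated methoxide or intermolecular conjugate addition to the cinnamoyl enone may overtake it. The fallback gives up the folding of ring A and makes the C7–C3' bond on a ready-made ring A by Friedel–Crafts alkylation; it sets out from 9 and rejoins the route at 22. The chalcone helichrysetin F1 would be made from purchased 1-(2,4-dihydroxy-6-methoxyphenyl)ethanone and 4-hydroxybenzaldehyde (KOH, EtOH, rt; Claisen–Schmidt condensation). Treatment of F1 with 9 and camphorsulfonic acid (MeCN/CH2Cl2, −20 °C → rt) should ionise the allylic alcohol to the C5–C7 allyl cation stabilised by ring C, which C3' of the phloroglucinol ring captures to give the tris-silyl ether of calyxin B F2; the C3 silyl ether blocks intramolecular capture by O3. Bu4NF/AcOH in THF would then give 22. The cost is loss of control at C7 and competing attack at C5' and at C5, so the C7 epimer and regioisomers would have to be removed by preparative HPLC.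

2. Step 10. Enolate 18 may add in conjugate fashion to C6 of the pyranone or to the styryl terminus instead of to the lactone carbonyl, or proton transfer may stop the acylation early. The fallback assembles the chain by two separate acylations without the pyranone; it sets out from 11 (and uses 13) and rejoins the route at 19. Purchased (E)-3-methoxybut-2-enoic acid would be converted with (COCl)2 and N,N-dimethylformamide (cat.) in CH2Cl2 to (E)-3-methoxybut-2-enoyl chloride F3. The lithium enolate of 11 (LiN(i-Pr)2, THF, −78 °C, excess enolate) would be C-acylated by F3 to give β-keto ester F4. In parallel, 13 would be converted by Horner–Wadsworth–Emmons reaction with diethyl {2-[methoxy(methyl)amino]-2-oxoethyl}phosphonate (NaH, THF) to the N-methoxy-N-methyl cinnamamide F5. The dianion of F4 (LiN(i-Pr)2, 2.2 equiv, THF, −78 °C; C3' enolate plus γ-deprotonation at the C1' methyl group) would then be acylated at C1' by F5 to give 19.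

3. Step 7. Under hot, weakly acidic conditions the electron-rich 4-silyloxycinnamyl alcohol may ionise, which would erode the C5 configuration or transpose the allylic oxygen before the rearrangement takes place. The fallback is an Ireland–Claisen rearrangement under basic conditions at low temperature; it sets out from 9 and rejoins the route at 11. Acetylation of 9 (Ac2O, pyridine, 4-(dimethylamino)pyridine, CH2Cl2) would give the allylic acetate F6. Treatment with LiN(i-Pr)2 and Me3SiCl (THF, −78 °C → rt) would form the silyl ketene acetal, which rearranges through the same chair transition state and gives, after aqueous work-up, the carboxylic acid F7. Esterification with Me3SiCHN2 (MeOH/toluene, 0 °C) would give 11.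

Further compounds
F1 | step 11 | helichrysetin, (E)-1-(2,4-dihydroxy-6-methoxyphenyl)-3-(4-hydroxyphenyl)prop-2-en-1-one | COc1cc(O)cc(O)c1C(=O)/C=C/c1ccc(O)cc1
F2 | step 11 | tris-silyl ether of calyxin B (TBS on O3 and on rings C and D) | COc1cc(O)c([C@@H](/C=C/C[C@@H](O[Si](C)(C)C(C)(C)C)CCc2ccc(O[Si](C)(C)C(C)(C)C)cc2)c2ccc(O[Si](C)(C)C(C)(C)C)cc2)c(O)c1C(=O)/C=C/c1ccc(O)cc1
F3 | step 10 | (E)-3-methoxybut-2-enoyl chloride | CO/C(C)=C/C(=O)Cl
F4 | step 10 | methyl (3R,4E,7S)-2-[(E)-3-methoxybut-2-enoyl]-7-(TBSO)-3,9-bis[4-(TBSO)phenyl]non-4-enoate (C2 epimers) | COC(=O)C(C(=O)/C=C(/OC)C)[C@@H](/C=C/C[C@@H](O[Si](C)(C)C(C)(C)C)CCc1ccc(O[Si](C)(C)C(C)(C)C)cc1)c1ccc(O[Si](C)(C)C(C)(C)C)cc1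
F5 | step 10 | (E)-N-methoxy-N-methyl-3-[4-(TBSO)phenyl]prop-2-enamide | CON(C)C(=O)/C=C/c1ccc(O[Si](C)(C)C(C)(C)C)cc1
F6 | step 7 | (3S,5S,6E)-3-(TBSO)-1,7-bis[4-(TBSO)phenyl]hept-6-en-5-yl acetate | CC(=O)O[C@H](/C=C/c1ccc(O[Si](C)(C)C(C)(C)C)cc1)C[C@@H](O[Si](C)(C)C(C)(C)C)CCc1ccc(O[Si](C)(C)C(C)(C)C)cc1
F7 | step 7 | (3S,4E,7S)-7-(TBSO)-3,9-bis[4-(TBSO)phenyl]non-4-enoic acid | OC(=O)C[C@@H](/C=C/C[C@@H](O[Si](C)(C)C(C)(C)C)CCc1ccc(O[Si](C)(C)C(C)(C)C)cc1)c1ccc(O[Si](C)(C)C(C)(C)C)cc1
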